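**Plan**
- Butenolide numbering: O1, C2 (lactone C=O), C3 (OH), C4 (phenyl), C5 (quaternary, R).
- Retrosynthetic cuts, in order: benzyl placed on the C3 oxygen, C4–phenyl (Suzuki), C3–C4 (Dieckmann), C5–CH2Ar (malonate alkylation), C5–O1 (carboxylate displacement), then the pyran ring of the chroman.
- Enabling feature: C5 bears a CO2Me carbon and ring carbon C4. In a tetronate, C4 is also at the carboxyl level, so both can be the twin esters of an achiral malonate whose central carbon already holds O1 and the chromanylmethyl group.
- Forward order: the pyran ring of the chroman closes first, the benzylic bromide is joined to an acyloxymalonate, the lactone ring closes in step 7, and the phenyl ring is attached afterwards.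
- Stereochemistry: C5 is the only stereocentre. It is set in step 7, where a chiral lithium amide aggregate directs the glycolate enolate to the pro-S ester, and as a quaternary carbon it cannot epimerise later.

Key step: step 7

Assumption: no precedent fixes the sense of induction in step 7. The tetraamine (this recoverable reagent is obtainable in both forms) is used as whichever enantiomer delivers the (R)-tetronate.

Step 1
Reactants: 1 4-hydroxybenzaldehyde; 2 prenyl bromide (1-bromo-3-methylbut-2-ene)
Product: 3 4-hydroxy-3-(3-methylbut-2-en-1-yl)benzaldehyde
Conditions: KOH, H2O, rt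
Reagents that add atoms: none
Why: Ortho C-alkylation of a phenoxide in water, in which hydrogen bonding masks the oxygen, the formyl group blocks the para position, and the soft allylic bromide is taken up at the ring carbon next to the OH, a reaction known for this very phenol.

Step 2
Reactants: 3 4-hydroxy-3-(3-methylbut-2-en-1-yl)benzaldehyde
Product: 4 2,2-dimethylchroman-6-carbaldehyde
Conditions: p-TsOH·H2O (cat.), toluene, 80 °C
Reagents that add atoms: none
Why: Acid-catalysed intramolecular hydroalkoxylation, in which Markovnikov protonation of the trisubstituted alkene gives a tertiary cation that the neighbouring phenol oxygen captures to close the six-membered pyran ring, while the aldehyde is inert to catalytic acid.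

Step 3
Reactants: 4 2,2-dimethylchroman-6-carbaldehyde
Product: 5 (2,2-dimethylchroman-6-yl)methanol
Conditions: NaBH4, MeOH, 0 °C
Reagents that add atoms: none
Why: Borohydride reduction of an aromatic aldehyde in a molecule that holds nothing else reducible.

Step 4
Reactants: 5 (2,2-dimethylchroman-6-yl)methanol
Product: 6 6-(bromomethyl)-2,2-dimethylchroman
Conditions: PBr3, Et2O, 0 °C; used without chromatography
Reagents that add atoms: phosphorus tribromide, BrP(Br)Br
Why: Standard conversion of a benzylic alcohol into the bromide (SN2 on the phosphite ester), and because the para oxygen makes the bromide labile it is carried straight into step 6.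

Step 5
Reactants: 7 dimethyl 2-bromomalonate; 8 2-(benzyloxy)acetic acid
Product: 9 dimethyl 2-[2-(benzyloxy)acetoxy]malonate
Conditions: KHCO3, DMF, rt
Reagents that add atoms: none
Why: SN2 displacement of the doubly activated secondary bromide by the carboxylate oxygen of 8, the usual entry to acyloxymalonates, with bicarbonate too weak a base to deprotonate 7 and start its self-condensation.

Step 6
Reactants: 6 6-(bromomethyl)-2,2-dimethylchroman; 9 dimethyl 2-[2-(benzyloxy)acetoxy]malonate
Product: 10 dimethyl 2-[2-(benzyloxy)acetoxy]-2-[(2,2-dimethylchroman-6-yl)methyl]malonate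
Conditions: K2CO3, DMF, 0 °C to rt
Reagents that add atoms: none
Why: Malonate alkylation, in which carbonate removes only the C–H between the two esters of 9 and the reactive benzylic bromide alkylates that carbon, while the product has no proton that carbonate can take, so no premature racemic ring closure should occur.

Step 7
Reactants: 10 dimethyl 2-[2-(benzyloxy)acetoxy]-2-[(2,2-dimethylchroman-6-yl)methyl]malonate
Product: 13 methyl (R)-4-(benzyloxy)-2-[(2,2-dimethylchroman-6-yl)methyl]-3-hydroxy-5-oxo-2,5-dihydrofuran-2-carboxylate, via lithium enolate 11 (not isolated), via lithium tetronate 12 (not isolated)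
Conditions: C2-symmetric N1,N3-bis[1-phenyl-2-(piperidin-1-yl)ethyl]propane-1,3-diamine (1.1 equiv, enantiomer chosen for the R configuration of 13), n-BuLi (2.1 equiv), THF, 0 °C; then slow addition of 10, −78 °C; 1 M HCl work-up (amine recovered from the aqueous phase)
Reagents that add atoms: none
Why: Proposed new method: the chiral dilithium amide takes a proton from the OCH2 group of the glycolate ester, the only acidic C–H in 10, and leaves the lithium-chelated enolate 11 (OLi and OBn cis) in a mixed amide–enolate aggregate that the ligand cannot leave, because its protonated arm and its remaining N–Li arm belong to one tetradentate molecule; C3 then adds to one ester carbonyl on C5, methoxide departs, and the second N–Li arm deprotonates the β-keto lactone to the tetronate 12, which makes the closure irreversible and erases the transient centres at C3 and C4. The closest known reactions are the Lacey–Dieckmann cyclisation of α-(benzyloxyacetoxy) esters with achiral lithium amides to 3-benzyloxytetronic acids, enantioselective C–C bond formation of lithium enolates held in mixed aggregates with this class of chiral lithium amides, and the catalytic desymmetrisation of disubstituted malonates by reduction or lactonisation; what is new is their combination, an acylation in which the chiral aggregate selects between two enantiotopic esters. The lactone ring O1–C2–C3–C4–C5 closes 5-exo-trig at the ester carbonyl and enolendo with respect to the enolate, a formally unfavourable mode that every Lacey–Dieckmann closure nevertheless follows, since free rotation about the C2–O1 bond of the enolate lifts C4 over the π face of C3. C5 is the only lasting stereocentre and becomes R when the pro-S ester is attacked: the ligand screens one face of the enolate, and on the open face the bulky chromanylmethyl group should turn away from the aggregate while the spectator ester can bind lithium, so that the choice of enolate face is translated into a choice of ester. Besides this group selectivity the step needs chemoselective enolisation, which the substrate secures through its quaternary C5 (no second enolisable site, no Chan rearrangement), while the hindered amide and −78 °C suppress attack on the esters and fragmentation of the enolate to a ketene.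

Step 8
Reactants: 13 methyl (R)-4-(benzyloxy)-2-[(2,2-dimethylchroman-6-yl)methyl]-3-hydroxy-5-oxo-2,5-dihydrofuran-2-carboxylate
Product: 14 methyl (R)-4-(benzyloxy)-2-[(2,2-dimethylchroman-6-yl)methyl]-5-oxo-3-{[(trifluoromethyl)sulfonyl]oxy}-2,5-dihydrofuran-2-carboxylate
Conditions: Tf2O, i-Pr2NEt, CH2Cl2, −78 °C
Reagents that add atoms: trifluoromethanesulfonic anhydride, O=S(=O)(OS(=O)(=O)C(F)(F)F)C(F)(F)F
Why: Enol triflate formation from a tetronic acid, which with Tf2O and a hindered amine at low temperature takes place at the C4 enol oxygen and leaves C5 untouched.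

Step 9
Reactants: 14 the C4 enol triflate; 15 phenylboronic acid
Product: 16 methyl (R)-4-(benzyloxy)-2-[(2,2-dimethylchroman-6-yl)methyl]-5-oxo-3-phenyl-2,5-dihydrofuran-2-carboxylate
Conditions: Pd(OAc)2 (cat.), SPhos (cat.), K3PO4, toluene–H2O (20:1), 60 °C
Reagents that add atoms: none
Why: Suzuki–Miyaura coupling of a 4-triflyloxy-2(5H)-furanone, an electron-poor vinylogous acyl triflate that adds readily to Pd(0), with a bulky electron-rich biaryl phosphine to cope with the flanking quaternary C5 and the C3 benzyloxy group, and with no proton on C5 that the base could remove.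

Step 10
Reactants: 16 methyl (R)-4-(benzyloxy)-2-[(2,2-dimethylchroman-6-yl)methyl]-5-oxo-3-phenyl-2,5-dihydrofuran-2-carboxylate
Product: 17 4'-dehydroxy aspernolide A, methyl (R)-2-[(2,2-dimethylchroman-6-yl)methyl]-4-hydroxy-5-oxo-3-phenyl-2,5-dihydrofuran-2-carboxylate
Conditions: H2 (1 atm), 10% Pd/C, EtOAc, rt
Reagents that add atoms: none
Why: Catalytic hydrogenolysis of the O-benzyl enol ether, under which the tetrasubstituted conjugated C3=C4 bond, the hindered C5–O1 bond, the methyl ester and the chroman ether should stay intact, releasing the stable α-hydroxybutenolide.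

**Compound list**
1 | 4-hydroxybenzaldehyde | O=Cc1ccc(O)cc1 | starting material
2 | prenyl bromide (1-bromo-3-methylbut-2-ene) | CC(C)=CCBr | starting material
3 | 4-hydroxy-3-(3-methylbut-2-en-1-yl)benzaldehyde | CC(C)=CCc1cc(C=O)ccc1O | intermediate
4 | 2,2-dimethylchroman-6-carbaldehyde | CC1(C)CCc2cc(C=O)ccc2O1 | intermediate
5 | (2,2-dimethylchroman-6-yl)methanol | CC1(C)CCc2cc(CO)ccc2O1 | intermediate
6 | 6-(bromomethyl)-2,2-dimethylchroman | CC1(C)CCc2cc(CBr)ccc2O1 | intermediate
7 | dimethyl 2-bromomalonate | COC(=O)C(Br)C(=O)OC | starting material
8 | 2-(benzyloxy)acetic acid | OC(=O)COCc1ccccc1 | starting material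
9 | dimethyl 2-[2-(benzyloxy)acetoxy]malonate | COC(=O)C(OC(=O)COCc1ccccc1)C(=O)OC | intermediate
10 | dimethyl 2-[2-(benzyloxy)acetoxy]-2-[(2,2-dimethylchroman-6-yl)methyl]malonate (achiral, prochiral central carbon) | COC(=O)C(Cc1ccc2c(c1)CCC(C)(C)O2)(OC(=O)COCc1ccccc1)C(=O)OC | intermediate
11 | lithium enolate of the glycolate ester of 10 (OLi and OBn cis on the C=C) | COC(=O)C(Cc1ccc2c(c1)CCC(C)(C)O2)(O/C([O-])=C/OCc1ccccc1)C(=O)OC.[Li+] | intermediate
12 | lithium (R)-tetronate, the lithium salt of 13 | COC(=O)[C@]1(Cc2ccc3c(c2)CCC(C)(C)O3)OC(=O)C(OCc2ccccc2)=C1[O-].[Li+] | intermediate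
13 | methyl (R)-4-(benzyloxy)-2-[(2,2-dimethylchroman-6-yl)methyl]-3-hydroxy-5-oxo-2,5-dihydrofuran-2-carboxylate | COC(=O)[C@]1(Cc2ccc3c(c2)CCC(C)(C)O3)OC(=O)C(OCc2ccccc2)=C1O | intermediate
14 | methyl (R)-4-(benzyloxy)-2-[(2,2-dimethylchroman-6-yl)methyl]-5-oxo-3-{[(trifluoromethyl)sulfonyl]oxy}-2,5-dihydrofuran-2-carboxylate | COC(=O)[C@]1(Cc2ccc3c(c2)CCC(C)(C)O3)OC(=O)C(OCc2ccccc2)=C1OS(=O)(=O)C(F)(F)F | intermediate
15 | phenylboronic acid | OB(O)c1ccccc1 | starting material
16 | methyl (R)-4-(benzyloxy)-2-[(2,2-dimethylchroman-6-yl)methyl]-5-oxo-3-phenyl-2,5-dihydrofuran-2-carboxylate | COC(=O)[C@]1(Cc2ccc3c(c2)CCC(C)(C)O3)OC(=O)C(OCc2ccccc2)=C1c1ccccc1 | intermediate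
17 | 4'-dehydroxy aspernolide A, methyl (R)-2-[(2,2-dimethylchroman-6-yl)methyl]-4-hydroxy-5-oxo-3-phenyl-2,5-dihydrofuran-2-carboxylate | COC(=O)[C@]1(Cc2ccc3c(c2)CCC(C)(C)O3)OC(=O)C(O)=C1c1ccccc1 | target

Total step count: 10. Longest linear sequence: 9 (steps 1–4 and 6–10; step 5 is the side branch).

**Steps most likely to fail**

Step 7. The two enantiotopic esters may be poorly discriminated, because the aggregate could be too loosely organised at the moment of C–C bond formation. The enolate may also fragment to a ketene and an alkoxide.
- The fallback uses known chemistry and replaces desymmetrisation by racemic closure plus classical resolution.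
- It sets out from 10. The ordinary Lacey–Dieckmann cyclisation with LiHMDS in THF at −78 °C should give racemic methyl 4-(benzyloxy)-2-[(2,2-dimethylchroman-6-yl)methyl]-3-hydroxy-5-oxo-2,5-dihydrofuran-2-carboxylate F1.
- This is a strong vinylogous acid. It is combined with 1-phenylethylamine, using the enantiomer that gives the less soluble pairing with (R)-13, and the diastereomeric salt 1-phenylethylammonium (R)-tetronate F2 is crystallised to constant rotation.
- Acidification brings the route back to 13.
- The same salt crystallisation can also raise the purity of material from a step 7 that is only partly selective.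

Step 9. Transmetalation may be slow at a carbon flanked by the quaternary C5 and the C3 benzyloxy group. Base-induced S–O cleavage of the triflate and protodeboronation would then take over.
- The fallback drops both the sulfonate and the base.
- It sets out from 13. Oxalyl bromide with catalytic DMF in CH2Cl2 at 0 °C (Vilsmeier-type halogenation of a tetronic acid) should give methyl (S)-4-(benzyloxy)-3-bromo-2-[(2,2-dimethylchroman-6-yl)methyl]-5-oxo-2,5-dihydrofuran-2-carboxylate F3.
- F3 has the same spatial arrangement; the descriptor changes only because bromine raises the rank of C4.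
- A Negishi coupling with phenylzinc chloride and Pd(PPh3)4 in THF at rt then returns to the route at 16.

Step 6. The electron-rich benzylic bromide may be lost by ionisation and self-alkylation before the hindered carbanion captures it. Acyl transfer within the anion of 9 is a second risk.
- The fallback forms the C5–CH2 bond by condensation and introduces the oxygen afterwards.
- It sets out from aldehyde 4. Knoevenagel condensation with dimethyl malonate (piperidine, AcOH, toluene, azeotropic removal of water) gives dimethyl 2-[(2,2-dimethylchroman-6-yl)methylene]malonate F4.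
- Hydrogenation (H2, Pd/C, EtOAc) gives dimethyl 2-[(2,2-dimethylchroman-6-yl)methyl]malonate F5.
- Base-catalysed aerobic hydroxylation (Cs2CO3 cat., O2, P(OEt)3, DMSO, rt) gives dimethyl 2-[(2,2-dimethylchroman-6-yl)methyl]-2-hydroxymalonate F6.
- Acylation of the tertiary alcohol with benzyloxyacetyl chloride (pyridine, DMAP cat., CH2Cl2) comes back to the route at 10.

**Further compounds**
F1 | step 7 | racemic methyl 4-(benzyloxy)-2-[(2,2-dimethylchroman-6-yl)methyl]-3-hydroxy-5-oxo-2,5-dihydrofuran-2-carboxylate | COC(=O)C1(Cc2ccc3c(c2)CCC(C)(C)O3)OC(=O)C(OCc2ccccc2)=C1O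
F2 | step 7 | 1-phenylethylammonium salt of (R)-13 (one diastereomer; the SMILES omits the configuration of the amine) | COC(=O)[C@]1(Cc2ccc3c(c2)CCC(C)(C)O3)OC(=O)C(OCc2ccccc2)=C1[O-].CC([NH3+])c1ccccc1
F3 | step 9 | methyl (S)-4-(benzyloxy)-3-bromo-2-[(2,2-dimethylchroman-6-yl)methyl]-5-oxo-2,5-dihydrofuran-2-carboxylate | COC(=O)[C@]1(Cc2ccc3c(c2)CCC(C)(C)O3)OC(=O)C(OCc2ccccc2)=C1Br
F4 | step 6 | dimethyl 2-[(2,2-dimethylchroman-6-yl)methylene]malonate | COC(=O)C(=Cc1ccc2c(c1)CCC(C)(C)O2)C(=O)OC
F5 | step 6 | dimethyl 2-[(2,2-dimethylchroman-6-yl)methyl]malonate | COC(=O)C(Cc1ccc2c(c1)CCC(C)(C)O2)C(=O)OC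
F6 | step 6 | dimethyl 2-[(2,2-dimethylchroman-6-yl)methyl]-2-hydroxymalonate | COC(=O)C(O)(Cc1ccc2c(c1)CCC(C)(C)O2)C(=O)OC
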